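**Assumptions.** (1) The chiral IDPi enantiomer is chosen to give the (R)-quaternary centre of 3. (2) The phenol is carried as its TBS ether and released in the last step.

## Retrosynthetic overview
1. The target is the p-hydroxybenzoate of epoxy-diol 16. The α-epoxide comes from hydroxyl-directed epoxidation of the ring alkene in diol 14.
2. Diol 14 comes from Evans–Saksena directed reduction of ketone 13, which makes the C-6 carbinol centre and erases any epimer mixture. Ketone 13 comes from oxidation of the carbinol in 12, and 12 comes from α-face addition of isopropyl to the hydroazulenone 9.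
3. The cycloheptene ring of 9 is closed by ring-closing metathesis of diene 8, which carries an allyl group on the quaternary carbon and a methallyl group on the carbinol carbon.
4. Diene 8 comes from a Mukaiyama aldol of silyl enol ether 3 with 3-methylbut-3-enal (5). The enol ether is regiospecific and already carries the quaternary centre.
5. Enol ether 3 comes from a new catalytic enantioselective conjugate allylation of 3-methylcyclopentenone. Ring order: cyclopentane with its quaternary centre first, then the seven-membered ring by RCM.

## Route

**Step 1**
Reactants: 1 (3-methylcyclopent-2-en-1-one); 2 (allyltrimethylsilane)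
Product: 3 ((3R)-3-allyl-3-methyl-1-(trimethylsilyloxy)cyclopent-1-ene)
Conditions: (S,S)-IDPi (5 mol %), cyclohexane, −30 °C, 72 h
Reagents that add atoms: allyltrimethylsilane (2), C=CC[Si](C)(C)C (adds allyl and Me3Si)
Why: Proposed new method: the confined chiral imidodiphosphorimidate acid reacts with allylsilane (losing propene) to give a chiral silylium–anion pair. This O-silylates the β,β-disubstituted enone, and the allylsilane attacks the β-carbon on one enantioface of the silyloxyallyl cation, forming the all-carbon quaternary stereocentre. The β-silyl cation then loses Me3Si⁺, which regenerates the catalyst and leaves the enol ether regiospecifically at Ci=Ca. The closest known reactions are the Lewis-acid Hosomi–Sakurai conjugate allylation of enones and IDPi-catalysed Mukaiyama–Michael additions. The new feature is an enantioselective catalytic version on a β,β-disubstituted cyclopentenone.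

**Step 2**
Reactants: 4 (3-methylbut-3-en-1-ol)
Product: 5 (3-methylbut-3-enal)
Conditions: DMP, NaHCO3, CH2Cl2, 0 °C, 1 h; used immediately as a cold solution
Reagents that add atoms: none
Why: Dess–Martin oxidation of a primary alcohol; the 1,1-disubstituted alkene is untouched.

**Step 3**
Reactants: 3; 5
Product: 6 (3-allyl-2-(1-hydroxy-3-methylbut-3-enyl)-3-methylcyclopentanone; Ci–Ch bond cis to the angular Me; Ch epimers not controlled)
Conditions: TiCl4, CH2Cl2, −78 °C, 1 h; then 1 M HCl, THF, rt
Reagents that add atoms: 3-methylbut-3-enal (5), CC(=C)CC=O
Why: Mukaiyama aldol. The enol-ether carbon Ci is attacked by the aldehyde from the face anti to the larger allyl group and syn to Me, which gives the future trans ring fusion. The Ch configuration is erased in Steps 8–9.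

**Step 4**
Reactants: 6; 7 (tert-butyldimethylsilyl chloride)
Product: 8 (Ch-OTBS ether of 6)
Conditions: TBSCl, imidazole, DMAP (cat.), DMF, 40 °C
Reagents that add atoms: TBSCl (7), CC(C)(C)[Si](C)(C)Cl (adds TBS)
Why: Silyl protection of the secondary alcohol prevents retro-aldol and alkoxide chelation in the later Grignard step.

**Step 5**
Reactants: 8
Product: 9 ((3aR-type) trans-fused hydroazulenone with an endocyclic Z-trisubstituted alkene and Ch-OTBS)
Conditions: Hoveyda–Grubbs II (5 mol %), toluene (0.004 M), 80 °C, 6 h
Reagents that add atoms: none (ethylene is lost)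
Why: Ring-closing metathesis of the monosubstituted allyl alkene with the 1,1-disubstituted methallyl alkene forms the cycloheptene ring. No new stereocentre forms, and Cq and Ci are untouched.

**Step 6**
Reactants: 9; 10 (isopropylmagnesium chloride)
Product: 11 (tertiary alcohol, Ch-OTBS)
Conditions: iPrMgCl·LaCl3·2LiCl (1.5 equiv), THF, −40 → 0 °C
Reagents that add atoms: iPrMgCl (10), CC(C)[Mg]Cl (adds isopropyl)
Why: Lanthanum-moderated Grignard 1,2-addition. The nucleophile attacks from the α face, anti to the β-disposed Ci–Ch bond and the angular Me, which puts iPr α and OH β.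

**Step 7**
Reactants: 11
Product: 12 (diol, Ch epimers)
Conditions: TBAF, THF, 0 °C → rt, 3 h
Reagents that add atoms: none
Why: Fluoride cleavage of the secondary TBS ether; the tertiary alcohol, alkene and ring fusion are unaffected.

**Step 8**
Reactants: 12
Product: 13 (β-hydroxy ketone, Ch=O)
Conditions: DMP, NaHCO3, CH2Cl2, 0 °C, 1 h
Reagents that add atoms: none
Why: Dess–Martin oxidation is selective for the secondary alcohol over the tertiary one and converges both Ch epimers to one ketone. Buffering and low temperature protect Ci from epimerization and retro-aldol.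

**Step 9**
Reactants: 13
Product: 14 (diol, Ch-OH α)
Conditions: Me4NBH(OAc)3, MeCN/AcOH (1:1), −20 → 0 °C
Reagents that add atoms: none (hydride only)
Why: Evans–Saksena reduction. The β-tertiary hydroxyl binds the borate and delivers hydride intramolecularly to the β face of the Ch ketone. This gives the anti-1,3-diol, which is Ch–O α with Ca–OH β, as in the target.

**Step 10**
Reactants: 14; 15 (tert-butyl hydroperoxide)
Product: 16 (α-epoxy diol)
Conditions: VO(acac)2 (5 mol %), TBHP (2 equiv, in decane), CH2Cl2, 0 °C
Reagents that add atoms: TBHP (15), CC(C)(C)OO (supplies the epoxide O)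
Why: Sharpless–Michaelson hydroxyl-directed epoxidation. The vanadium alkoxide at the α Ch-OH delivers O to the α face of the homoallylic trisubstituted alkene, giving the cis-epoxide (O α, Me β). The β tertiary alcohol is remote from the alkene.

**Step 11**
Reactants: 16; 17 (4-(tert-butyldimethylsilyloxy)benzoic acid)
Product: 18 (TBS-protected p-hydroxybenzoate ester)
Conditions: EDC·HCl, DMAP, CH2Cl2, rt, 16 h
Reagents that add atoms: 17, CC(C)(C)[Si](C)(C)Oc1ccc(cc1)C(=O)O (adds the aroyl group)
Why: Steglich esterification acylates only the secondary Ch-OH with retention; the hindered tertiary alcohol and the epoxide are unaffected.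

**Step 12**
Reactants: 18
Product: 19 (target)
Conditions: TBAF/AcOH (1:1), THF, 0 °C, 1 h
Reagents that add atoms: none
Why: Buffered fluoride removes the aryl TBS ether without cleaving the ester or opening the epoxide.

## Compound list
1 | 3-methylcyclopent-2-en-1-one | CC1=CC(=O)CC1 | starting material
2 | allyltrimethylsilane | C=CC[Si](C)(C)C | starting material
3 | (3R)-3-allyl-3-methyl-1-(trimethylsilyloxy)cyclopent-1-ene | C=CC[C@@]1(C)CCC(O[Si](C)(C)C)=C1 | intermediate
4 | 3-methylbut-3-en-1-ol | CC(=C)CCO | starting material
5 | 3-methylbut-3-enal | CC(=C)CC=O | intermediate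
6 | aldol 6 (Ch epimers, Ch undefined) | C=CC[C@@]1(C)CCC(=O)[C@@H]1C(O)CC(C)=C | intermediate
7 | tert-butyldimethylsilyl chloride | CC(C)(C)[Si](C)(C)Cl | starting material
8 | TBS ether of 6 | C=CC[C@@]1(C)CCC(=O)[C@@H]1C(O[Si](C)(C)C(C)(C)C)CC(C)=C | intermediate
9 | trans-hydroazulenone, Ch-OTBS | O=C1CC[C@]2(C)CC=C(C)CC(O[Si](C)(C)C(C)(C)C)[C@H]21 | intermediate
10 | isopropylmagnesium chloride | CC(C)[Mg]Cl | starting material
11 | tertiary alcohol, Ch-OTBS | CC(C)[C@]1(O)CC[C@]2(C)CC=C(C)CC(O[Si](C)(C)C(C)(C)C)[C@H]21 | intermediate
12 | diol (Ch epimers) | CC(C)[C@]1(O)CC[C@]2(C)CC=C(C)CC(O)[C@H]21 | intermediate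
13 | hydroxy ketone | CC(C)[C@]1(O)CC[C@]2(C)CC=C(C)CC(=O)[C@H]21 | intermediate
14 | diol | CC(C)[C@]1(O)CC[C@]2(C)CC=C(C)C[C@H](O)[C@H]21 | intermediate
15 | tert-butyl hydroperoxide | CC(C)(C)OO | starting material
16 | α-epoxy diol | CC(C)[C@]1(O)CC[C@]2(C)C[C@@H]3O[C@]3(C)C[C@H](O)[C@H]21 | intermediate
17 | 4-(TBSO)benzoic acid | CC(C)(C)[Si](C)(C)Oc1ccc(cc1)C(=O)O | starting material
18 | TBS-protected ester | CC(C)[C@]1(O)CC[C@]2(C)C[C@@H]3O[C@]3(C)C[C@H](OC(=O)c3ccc(O[Si](C)(C)C(C)(C)C)cc3)[C@H]21 | intermediate
19 | target | CC(C)[C@]1(O)CC[C@]2(C)C[C@@H]3O[C@]3(C)C[C@H](OC(=O)c3ccc(O)cc3)[C@H]21 | target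

## Totals
Total steps: 12, including the side-branch aldehyde preparation in Step 2. Longest linear sequence: 11 steps (1 → 3 → 6 → 8 → 9 → 11 → 12 → 13 → 14 → 16 → 18 → 19).

## Three steps most likely to fail
1. **Step 1 (proposed new enantioselective conjugate allylation).** A β,β-disubstituted cyclopentenone may be too unreactive for the silylium pair, or the ee may be low.
   Fallback: run a racemic TMSOTf-catalysed Hosomi–Sakurai to give racemic 3, carry it through to diol 14, and resolve by separating the (1S)-camphanate esters of the secondary alcohol followed by saponification. This uses known chemistry and accepts a 50% maximum yield.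
2. **Step 3 (Mukaiyama aldol).** The nucleophilic carbon is neopentyl-like, the aldehyde is prone to isomerization, and the Ci diastereoselectivity is modest.
   Fallback: cleave enol ether 3 with MeLi to the regiodefined lithium enolate, transmetalate to zinc or cerium, and add 5 through a chelated Zimmerman–Traxler aldol. This changes the mechanism from open-TS Lewis-acid catalysis to metal-enolate chelation control.
3. **Step 10 (directed epoxidation).** Homoallylic direction is weaker than allylic, and the angular Me may steer the epoxide to the wrong face.
   Fallback: use reagent-controlled Shi epoxidation (fructose-derived ketone, Oxone, pH 10.5) on 14, choosing the ketone enantiomer that delivers the α-epoxide. This replaces substrate control with catalyst control.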